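**Retrosynthetic overview**

1. Feature: the target is a 2H-chromen-6-ol with one stereocentre, C2 (S). O1 on C8a and C4 on C4a are ortho neighbours on the benzene ring, and C2 with its methyl, its C3–C4 arm and its C1'–C2' arm is the carbinol carbon of mevalonolactone with its two arms (chain carbons C1'–C6' counted from C2).
2. C2'–C3' is cut last, by a B-alkyl Suzuki coupling of a chromene ethyl iodide with the (E)-alkenyl iodide made from dihydro-β-ionone (alkyne formation, Zr-catalysed carboalumination). The C3=C4 alkene comes from a chroman-4-one by reduction and dehydration.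
3. The chromanone is cut at O1–C8a and C4–C4a together: 3-chloro-4-methoxybenzyne inserts between the tertiary oxygen and the carbonyl carbon of (S)-mevalonolactone, used as its trimethylsilyl ether. The chlorine steers the regiochemistry and is hydrogenolysed afterwards.
4. Rings: the benzene and cyclohexene rings are bought; the only ring made is the pyran ring, closed as the pyranone in the aryne step and desaturated later. C2 comes from esterase desymmetrisation of dimethyl 3-hydroxy-3-methylglutarate.
5. The aryl methyl ether is exchanged for a triisopropylsilyl ether at the chromanone stage, so that the phenol is freed cold at the end and the 2H-chromenolate is never heated (it could open to a quinone methide and lose C2).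

Key step: step 7

Remark: the esterase is taken to give the (S)-half-ester 2. Reduction of the acid arm (borane) and of the ester arm (LiBH4 on the carboxylate) lead to opposite lactone enantiomers, so either sense of the enzymatic step can be steered to (S)-4; the enantiomeric purity is to be assayed at 4.

**Route**

Step 1
Reactants: 1 dimethyl 3-hydroxy-3-methylpentanedioate (dimethyl 3-hydroxy-3-methylglutarate)
Product: 2 (3S)-3-hydroxy-5-methoxy-3-methyl-5-oxopentanoic acid
Conditions: pig liver esterase, 0.1 M phosphate buffer pH 8, pH-stat (1 M NaOH), 25 °C; HCl to pH 2, EtOAc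
Reagents that add atoms: water, O
Why: Enzymatic desymmetrisation of a prochiral diester (hydrolysis of one of the two enantiotopic ester arms) should give the (S)-half-ester, and this is the step that sets the carbon that becomes C2 of the target.

Step 2
Reactants: 2 (3S)-3-hydroxy-5-methoxy-3-methyl-5-oxopentanoic acid
Product: 4 (S)-mevalonolactone, (4S)-4-hydroxy-4-methyloxan-2-one, via dihydroxy ester 3 (not isolated)
Conditions: BH3·SMe2, THF, 0 °C to rt; MeOH; then p-TsOH·H2O (cat.), CH2Cl2, rt
Reagents that add atoms: none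
Why: Borane reduces the carboxylic acid far faster than the methyl ester (chemoselective acid reduction) and the δ-hydroxy ester lactonises under mild acid; the ester arm becomes the lactone carbonyl, so configuration and descriptor (S) are kept.

Step 3
Reactants: 4 (S)-mevalonolactone
Product: 5 (4S)-4-methyl-4-[(trimethylsilyl)oxy]oxan-2-one
Conditions: 1-(trimethylsilyl)imidazole, CH2Cl2, rt; evaporation, short-path distillation
Reagents that add atoms: 1-(trimethylsilyl)imidazole, C[Si](C)(C)n1ccnc1
Why: O-silylation of the tertiary alcohol with a strong silyl-transfer reagent gives the latent alkoxide for the aryne step; none of the bonds at C4 is touched.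

Step 4
Reactants: 6 2-chloro-3-methoxyphenol
Product: 7 2-chloro-3-methoxyphenyl N-isopropylcarbamate
Conditions: i-PrNCO, Et3N (cat.), CH2Cl2, rt
Reagents that add atoms: isopropyl isocyanate, CC(C)N=C=O
Why: Base-catalysed addition of the phenol to an isocyanate (carbamoylation) installs the directing group for ortho-metalation.

Step 5
Reactants: 7 2-chloro-3-methoxyphenyl N-isopropylcarbamate
Product: 11 2-chloro-3-methoxy-6-(trimethylsilyl)phenyl N-isopropylcarbamate, via N-silyl carbamate 8 (not isolated), via aryllithium 9 (not isolated), via bis-silyl carbamate 10 (not isolated)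
Conditions: TBSOTf, TMEDA, Et2O, 0 °C to rt; n-BuLi, TMEDA, −78 °C; TMSCl, −78 °C to rt; aq. NaHSO4
Reagents that add atoms: chlorotrimethylsilane, C[Si](C)(C)Cl
Why: Carbamate-directed ortho-lithiation with in situ N-silyl protection of the N–H, then silyl quench; the O-carbamate outranks the methoxy group as director and C6 is its only free ortho position, so silicon should enter at C6.

Step 6
Reactants: 11 2-chloro-3-methoxy-6-(trimethylsilyl)phenyl N-isopropylcarbamate
Product: 13 2-chloro-3-methoxy-6-(trimethylsilyl)phenyl trifluoromethanesulfonate, via silyl phenol 12 (not isolated)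
Conditions: DBU, Et2NH, MeCN, 40 °C; then PhNTf2, rt
Reagents that add atoms: N-phenylbis(trifluoromethanesulfonimide), O=S(=O)(N(c1ccccc1)S(=O)(=O)C(F)(F)F)C(F)(F)F
Why: E1cB cleavage of the N-monoalkyl carbamate (the isocyanate is trapped by Et2NH) and triflation of the phenoxide in one pot is the standard entry to ortho-silylaryl triflates.

Step 7
Reactants: 13 2-chloro-3-methoxy-6-(trimethylsilyl)phenyl trifluoromethanesulfonate; 5 (4S)-4-methyl-4-[(trimethylsilyl)oxy]oxan-2-one
Product: 16 (2S)-5-chloro-2-(2-hydroxyethyl)-6-methoxy-2-methylchroman-4-one, via 3-chloro-4-methoxybenzyne 14 (not isolated), via cesium alkoxide 15 (not isolated)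
Conditions: CsF, 18-crown-6, THF, 0 °C to rt, 13 added slowly to 5 (1.5 equiv); AcOH, 0 °C
Reagents that add atoms: none
Why: Proposed new method: fluoride removes both silyl groups, so the aryne 14 and the alkoxide 15 meet with no O–H in the flask; 15 adds to the aryne carbon remote from chlorine (the later C8a), the aryl anion at the later C4a attacks the lactone carbonyl, and the bridged tetrahedral adduct collapses with loss of the primary alkoxide to the aryl ketone. The closest known reactions are the xanthone annulation of arynes with salicylate esters and aryne σ-bond insertions that end in acyl transfer; new here are an aliphatic tertiary alkoxide as nucleophile and a lactone as the internal acyl donor. The pyranone ring closes by 6-exo-trig attack of C4a on the carbonyl carbon, which becomes C4. No stereocentre is created: C2 is the carbinol carbon of 5, none of its four bonds is broken, and (S) is carried over. The step needs regioselective aryne addition (O at C8a, acyl at C4a), secured by the C–Cl bond next to the aryne, which distorts the triple bond and stabilises the carbanion forming beside it, with the methoxy group acting in the same sense. It also needs acyl capture to outrun protonation, chloride loss and a second arylation, which is why the alcohol is used as its silyl ether, the solvent is THF and not MeCN, and 13 is added slowly to an excess of 5.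

Step 8
Reactants: 16 (2S)-5-chloro-2-(2-hydroxyethyl)-6-methoxy-2-methylchroman-4-one
Product: 17 (2S)-2-(2-hydroxyethyl)-6-methoxy-2-methylchroman-4-one
Conditions: H2 (1 atm), 10% Pd/C, NaOAc, MeOH, rt
Reagents that add atoms: none
Why: Catalytic hydrodechlorination of an aryl chloride activated by the ortho acyl group; the acetate buffer takes up HCl, and the aryl ketone should not be reduced under neutral conditions at 1 atm.

Step 9
Reactants: 17 (2S)-2-(2-hydroxyethyl)-6-methoxy-2-methylchroman-4-one
Product: 18 (2R)-2-(2-iodoethyl)-6-methoxy-2-methylchroman-4-one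
Conditions: I2, PPh3, imidazole, CH2Cl2, 0 °C to rt
Reagents that add atoms: iodine, II
Why: Appel iodination of the primary alcohol; C2 is not involved, and the descriptor changes from S to R only because the iodoethyl arm now outranks C3.

Step 10
Reactants: 18 (2R)-2-(2-iodoethyl)-6-methoxy-2-methylchroman-4-one
Product: 19 (2R)-6-hydroxy-2-(2-iodoethyl)-2-methylchroman-4-one
Conditions: BBr3, CH2Cl2, −78 to 0 °C; aq. NaHCO3
Reagents that add atoms: none
Why: Lewis-acid cleavage of the aryl methyl ether is done at the chromanone stage, where O1 is a weakly basic vinylogous ester oxygen and C2 cannot open electrocyclically, so that the phenol can be carried as a silyl ether and freed cold at the end.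

Step 11
Reactants: 19 (2R)-6-hydroxy-2-(2-iodoethyl)-2-methylchroman-4-one
Product: 20 (2R)-2-(2-iodoethyl)-2-methyl-6-[(triisopropylsilyl)oxy]chroman-4-one
Conditions: TIPSOTf, 2,6-lutidine, CH2Cl2, 0 °C
Reagents that add atoms: triisopropylsilyl trifluoromethanesulfonate, CC(C)[Si](OS(=O)(=O)C(F)(F)F)(C(C)C)C(C)C
Why: Silylation of the phenol with a silyl triflate and a non-nucleophilic base avoids N-alkylation by the primary iodide; the aryl silyl ether should withstand borohydride, catalytic acid, t-BuLi at −78 °C and aqueous phosphate.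

Step 12
Reactants: 20 (2R)-2-(2-iodoethyl)-2-methyl-6-[(triisopropylsilyl)oxy]chroman-4-one
Product: 22 {[(2S)-2-(2-iodoethyl)-2-methyl-2H-chromen-6-yl]oxy}triisopropylsilane, via chromanol 21 (not isolated)
Conditions: NaBH4, EtOH/THF, 0 °C to rt; aq. NH4Cl; then p-TsOH·H2O (cat.), toluene, 80 °C
Reagents that add atoms: none
Why: Ketone reduction then acid-catalysed E1 dehydration of the benzylic alcohol is the classical chroman-4-one to 2H-chromene sequence; the primary iodide, unlike a free hydroxyethyl arm, cannot trap the C4 cation as a bridged ether, the C4 stereocentre of 21 disappears and C2 is untouched.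

Step 13
Reactants: 23 dihydro-β-ionone, 4-(2,6,6-trimethylcyclohex-1-en-1-yl)butan-2-one
Product: 27 2-(but-3-yn-1-yl)-1,3,3-trimethylcyclohex-1-ene, via lithium enolate 24 (not isolated), via enol phosphate 25 (not isolated), via lithium acetylide 26 (not isolated)
Conditions: LiN(i-Pr)2, THF, −78 °C; ClP(O)(OEt)2, −78 °C to rt; LiN(i-Pr)2 (2.3 equiv), −78 °C to rt; H2O
Reagents that add atoms: none
Why: Kinetic deprotonation of the methyl ketone at CH3, O-phosphorylation and double elimination is the enol phosphate route from methyl ketones to terminal alkynes.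

Step 14
Reactants: 27 2-(but-3-yn-1-yl)-1,3,3-trimethylcyclohex-1-ene
Product: 29 2-[(3E)-4-iodo-3-methylbut-3-en-1-yl]-1,3,3-trimethylcyclohex-1-ene, via alkenylalane 28 (not isolated)
Conditions: Me3Al, Cp2ZrCl2 (25 mol %), CH2Cl2, 0 °C to rt; then I2, THF, −30 to 0 °C
Reagents that add atoms: trimethylaluminium, C[Al](C)C; iodine, II
Why: Negishi Zr-catalysed syn-carboalumination of the terminal alkyne puts methyl on the internal and aluminium on the terminal carbon, cis to each other, and iodinolysis with retention should give the (E)-iodide; the tetrasubstituted ring alkene does not react.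

Step 15
Reactants: 22 {[(2S)-2-(2-iodoethyl)-2-methyl-2H-chromen-6-yl]oxy}triisopropylsilane; 29 2-[(3E)-4-iodo-3-methylbut-3-en-1-yl]-1,3,3-trimethylcyclohex-1-ene
Product: 32 triisopropyl({(2S)-2-methyl-2-[(3E)-4-methyl-6-(2,6,6-trimethylcyclohex-1-en-1-yl)hex-3-en-1-yl]-2H-chromen-6-yl}oxy)silane, via alkyllithium 30 (not isolated), via lithium borate 31 (not isolated)
Conditions: 22, t-BuLi (2.1 equiv), Et2O, −78 °C; B-methoxy-9-BBN, THF, −78 °C to rt; then 29, Pd(dppf)Cl2 (5 mol %), K3PO4 (3 M aq.), DMF, rt
Reagents that add atoms: none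
Why: Lithium–iodine exchange and trapping with B-methoxy-9-BBN give the B-alkyl borate for a B-alkyl Suzuki–Miyaura coupling with the alkenyl iodide, which forms C2'–C3' with retention of the E geometry and touches neither C2 nor the chromene.

Step 16
Reactants: 32 triisopropyl({(2S)-2-methyl-2-[(3E)-4-methyl-6-(2,6,6-trimethylcyclohex-1-en-1-yl)hex-3-en-1-yl]-2H-chromen-6-yl}oxy)silane
Product: 33 (2S)-2-methyl-2-[(3E)-4-methyl-6-(2,6,6-trimethylcyclohex-1-en-1-yl)hex-3-en-1-yl]-2H-chromen-6-ol
Conditions: TBAF, AcOH, THF, 0 °C, exclusion of light and air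
Reagents that add atoms: none
Why: Fluoride cleavage of the aryl silyl ether, buffered so that the phenoxide is protonated at once and the 2H-chromene has no occasion to open to the quinone-methide form that would scramble C2.

**Compound list**

1 | dimethyl 3-hydroxy-3-methylpentanedioate | COC(=O)CC(C)(O)CC(=O)OC | starting material
2 | (3S)-3-hydroxy-5-methoxy-3-methyl-5-oxopentanoic acid | OC(=O)C[C@@](O)(C)CC(=O)OC | intermediate
3 | methyl (3S)-3,5-dihydroxy-3-methylpentanoate | OCC[C@@](O)(C)CC(=O)OC | intermediate
4 | (S)-mevalonolactone, (4S)-4-hydroxy-4-methyloxan-2-one | O1CC[C@@](O)(C)CC1=O | intermediate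
5 | (4S)-4-methyl-4-[(trimethylsilyl)oxy]oxan-2-one | O1CC[C@@](O[Si](C)(C)C)(C)CC1=O | intermediate
6 | 2-chloro-3-methoxyphenol | COc1cccc(O)c1Cl | starting material
7 | 2-chloro-3-methoxyphenyl N-isopropylcarbamate | COc1cccc(OC(=O)NC(C)C)c1Cl | intermediate
8 | 2-chloro-3-methoxyphenyl N-[tert-butyl(dimethyl)silyl]-N-isopropylcarbamate | COc1cccc(OC(=O)N(C(C)C)[Si](C)(C)C(C)(C)C)c1Cl | intermediate
9 | [3-chloro-2-({[tert-butyl(dimethyl)silyl](isopropyl)carbamoyl}oxy)-4-methoxyphenyl]lithium | COc1ccc([Li])c(OC(=O)N(C(C)C)[Si](C)(C)C(C)(C)C)c1Cl | intermediate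
10 | 2-chloro-3-methoxy-6-(trimethylsilyl)phenyl N-[tert-butyl(dimethyl)silyl]-N-isopropylcarbamate | COc1ccc([Si](C)(C)C)c(OC(=O)N(C(C)C)[Si](C)(C)C(C)(C)C)c1Cl | intermediate
11 | 2-chloro-3-methoxy-6-(trimethylsilyl)phenyl N-isopropylcarbamate | COc1ccc([Si](C)(C)C)c(OC(=O)NC(C)C)c1Cl | intermediate
12 | 2-chloro-3-methoxy-6-(trimethylsilyl)phenol | COc1ccc([Si](C)(C)C)c(O)c1Cl | intermediate
13 | 2-chloro-3-methoxy-6-(trimethylsilyl)phenyl trifluoromethanesulfonate | COc1ccc([Si](C)(C)C)c(OS(=O)(=O)C(F)(F)F)c1Cl | intermediate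
14 | 3-chloro-4-methoxybenzyne | COC1=C(Cl)C#CC=C1 | intermediate
15 | cesium (4S)-4-methyl-2-oxooxan-4-olate | O1CC[C@@]([O-])(C)CC1=O.[Cs+] | intermediate
16 | (2S)-5-chloro-2-(2-hydroxyethyl)-6-methoxy-2-methylchroman-4-one | OCC[C@@]1(C)CC(=O)c2c(Cl)c(OC)ccc2O1 | intermediate
17 | (2S)-2-(2-hydroxyethyl)-6-methoxy-2-methylchroman-4-one | OCC[C@@]1(C)CC(=O)c2cc(OC)ccc2O1 | intermediate
18 | (2R)-2-(2-iodoethyl)-6-methoxy-2-methylchroman-4-one | ICC[C@@]1(C)CC(=O)c2cc(OC)ccc2O1 | intermediate
19 | (2R)-6-hydroxy-2-(2-iodoethyl)-2-methylchroman-4-one | ICC[C@@]1(C)CC(=O)c2cc(O)ccc2O1 | intermediate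
20 | (2R)-2-(2-iodoethyl)-2-methyl-6-[(triisopropylsilyl)oxy]chroman-4-one | ICC[C@@]1(C)CC(=O)c2cc(O[Si](C(C)C)(C(C)C)C(C)C)ccc2O1 | intermediate
21 | (2R,4RS)-2-(2-iodoethyl)-2-methyl-6-[(triisopropylsilyl)oxy]chroman-4-ol | ICC[C@@]1(C)CC(O)c2cc(O[Si](C(C)C)(C(C)C)C(C)C)ccc2O1 | intermediate
22 | {[(2S)-2-(2-iodoethyl)-2-methyl-2H-chromen-6-yl]oxy}triisopropylsilane | ICC[C@@]1(C)C=Cc2cc(O[Si](C(C)C)(C(C)C)C(C)C)ccc2O1 | intermediate
23 | dihydro-β-ionone, 4-(2,6,6-trimethylcyclohex-1-en-1-yl)butan-2-one | CC(=O)CCC1=C(C)CCCC1(C)C | starting material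
24 | lithium 4-(2,6,6-trimethylcyclohex-1-en-1-yl)but-1-en-2-olate | [Li]OC(=C)CCC1=C(C)CCCC1(C)C | intermediate
25 | diethyl 4-(2,6,6-trimethylcyclohex-1-en-1-yl)but-1-en-2-yl phosphate | CCOP(=O)(OCC)OC(=C)CCC1=C(C)CCCC1(C)C | intermediate
26 | [4-(2,6,6-trimethylcyclohex-1-en-1-yl)but-1-yn-1-yl]lithium | [Li]C#CCCC1=C(C)CCCC1(C)C | intermediate
27 | 2-(but-3-yn-1-yl)-1,3,3-trimethylcyclohex-1-ene | C#CCCC1=C(C)CCCC1(C)C | intermediate
28 | dimethyl[(1E)-2-methyl-4-(2,6,6-trimethylcyclohex-1-en-1-yl)but-1-en-1-yl]alumane | C[Al](C)/C=C(\C)CCC1=C(C)CCCC1(C)C | intermediate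
29 | 2-[(3E)-4-iodo-3-methylbut-3-en-1-yl]-1,3,3-trimethylcyclohex-1-ene | I/C=C(\C)CCC1=C(C)CCCC1(C)C | intermediate
30 | {2-[(2S)-2-methyl-6-[(triisopropylsilyl)oxy]-2H-chromen-2-yl]ethyl}lithium | [Li]CC[C@@]1(C)C=Cc2cc(O[Si](C(C)C)(C(C)C)C(C)C)ccc2O1 | intermediate
31 | lithium 9-methoxy-9-{2-[(2S)-2-methyl-6-[(triisopropylsilyl)oxy]-2H-chromen-2-yl]ethyl}-9-boranuidabicyclo[3.3.1]nonane | [Li+].CO[B-]1(CC[C@@]2(C)C=Cc3cc(O[Si](C(C)C)(C(C)C)C(C)C)ccc3O2)C4CCCC1CCC4 | intermediate
32 | triisopropyl({(2S)-2-methyl-2-[(3E)-4-methyl-6-(2,6,6-trimethylcyclohex-1-en-1-yl)hex-3-en-1-yl]-2H-chromen-6-yl}oxy)silane | CC1=C(CC/C(C)=C/CC[C@@]2(C)C=Cc3cc(O[Si](C(C)C)(C(C)C)C(C)C)ccc3O2)C(C)(C)CCC1 | intermediate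
33 | (2S)-2-methyl-2-[(3E)-4-methyl-6-(2,6,6-trimethylcyclohex-1-en-1-yl)hex-3-en-1-yl]-2H-chromen-6-ol | CC1=C(CC/C(C)=C/CC[C@@]2(C)C=Cc3cc(O)ccc3O2)C(C)(C)CCC1 | target

**Step count and risks**

Total: 16 steps. Longest linear sequence: 11 steps (steps 1–3, 7–12, 15, 16; the branch through steps 4–6 is equally long).

Step 7 (proposed new method). What may go wrong:
- the aryl anion is protonated or loses chloride before it reaches the lactone carbonyl;
- the alkoxide 15 fragments by retro-aldol (which would also erode the configuration) or dehydrates;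
- the liberated primary alkoxide is arylated by a second aryne;
- the chromanone opens and recloses at C2 under the basic conditions.

The enantiomeric purity of 16 should therefore be checked against a racemic sample. Fallback, using known reactions and making the same two bonds in the opposite order: it sets out from 5. 2-Bromo-1-fluoro-4-methoxybenzene is converted with n-BuLi (THF, −78 °C) into (2-fluoro-5-methoxyphenyl)lithium F1. F1 adds once to the lactone carbonyl of 5 at −78 °C (C4–C4a) to give, after NH4Cl quench, (3S)-1-(2-fluoro-5-methoxyphenyl)-5-hydroxy-3-methyl-3-[(trimethylsilyl)oxy]pentan-1-one F2. CsF in DMF (rt to 60 °C) then removes the silyl group, and the tertiary alkoxide displaces the ortho fluorine by intramolecular SNAr (O1–C8a). This gives 17 directly, without chlorine, so the route is rejoined at 17 and step 8 is omitted.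

Step 1. What may go wrong: the esterase discriminates the two ester arms poorly, so that 2 and hence 4 are of low enantiomeric purity. Fallback, classical resolution in place of enzymatic selection: it sets out from 4 of insufficient enantiomeric purity. Heating with (R)-1-phenylethylamine (toluene, 80 °C) opens the lactone to the diastereomeric amides (3S)-3,5-dihydroxy-3-methyl-N-[(1R)-1-phenylethyl]pentanamide F3 and (3R)-3,5-dihydroxy-3-methyl-N-[(1R)-1-phenylethyl]pentanamide F4. F3 is separated by crystallisation or chromatography and F4 is discarded. The amide is hydrolysed (NaOH aq., reflux), and acidification (HCl, pH 2) relactonises to 4, where the route is rejoined before step 3.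

Step 15. What may go wrong: elimination or Wurtz-type coupling during the lithium–iodine exchange, attack of t-BuLi on the chromene double bond, or slow transmetalation with β-hydride loss from the alkylpalladium intermediate. Fallback, organozinc in place of organolithium and borate: it sets out from 22. Zinc insertion (Zn dust activated with 1,2-dibromoethane and TMSCl, LiCl, THF, 40 °C) gives {2-[(2S)-2-methyl-6-[(triisopropylsilyl)oxy]-2H-chromen-2-yl]ethyl}zinc iodide F5. F5 is coupled with 29 in a Negishi reaction (Pd(OAc)2, SPhos, THF, rt) to give 32, where the route is rejoined before step 16.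

**Further compounds**

F1 | step 7 | (2-fluoro-5-methoxyphenyl)lithium | [Li]c1cc(OC)ccc1F
F2 | step 7 | (3S)-1-(2-fluoro-5-methoxyphenyl)-5-hydroxy-3-methyl-3-[(trimethylsilyl)oxy]pentan-1-one | OCC[C@@](O[Si](C)(C)C)(C)CC(=O)c1cc(OC)ccc1F
F3 | step 1 | (3S)-3,5-dihydroxy-3-methyl-N-[(1R)-1-phenylethyl]pentanamide | OCC[C@@](O)(C)CC(=O)N[C@H](C)c1ccccc1
F4 | step 1 | (3R)-3,5-dihydroxy-3-methyl-N-[(1R)-1-phenylethyl]pentanamide | OCC[C@](O)(C)CC(=O)N[C@H](C)c1ccccc1
F5 | step 15 | {2-[(2S)-2-methyl-6-[(triisopropylsilyl)oxy]-2H-chromen-2-yl]ethyl}zinc iodide | I[Zn]CC[C@@]1(C)C=Cc2cc(O[Si](C(C)C)(C(C)C)C(C)C)ccc2O1
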